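The cyclohexene ring is read as a reduced 2-alkylcyclohexane-1,3-dione: the C6 carbinol and C10, the ring carbon bearing the OCH2 arm (C14), are the former carbonyl carbons flanking C5 (sesquiterpene numbering, ring C5–C10). Everything rests on the C10–C14 bond. A Stille coupling of the C10 enol triflate 20, a β-triflyloxy enone that already carries the trans-fused α-methylene lactone and the acetoxy side chain, with (tributylstannyl)methyl isobutyrate 22 delivers the complete isobutyryloxymethyl group in one operation and fixes the tetrasubstituted C5=C10 alkene. Only a ketone reduction follows; no hydroxyl protecting group is used.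

Key step: step 14

Remark: in compounds 9 to 18 the α-keto methine that bears the side chain (C5; C6 in the spiro names) is configurationally labile, so these compounds are carried as epimer mixtures written without configuration at that centre, which becomes sp2 in 19.

Step 1
Reactants: 1 (3E)-pent-3-en-2-one
Product: 2 (2R,3E)-pent-3-en-2-ol
Conditions: (S)-Me-CBS (10 mol %), catecholborane, toluene, −78 °C
Reagents that add atoms: none
Why: Corey–Bakshi–Shibata reduction in which the propenyl group is the large and methyl the small ketone substituent, so the (S)-oxazaborolidine directs hydride to the face that gives the (R)-carbinol, and catecholborane at −78 °C reduces the enone 1,2 without hydroborating the alkene.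

Step 2
Reactants: 2 (2R,3E)-pent-3-en-2-ol; 3 3-chlorocyclohex-2-en-1-one
Product: 5 2-[(2S,3E)-pent-3-en-2-yl]cyclohexane-1,3-dione, via allyl vinylogous ester 4 (not isolated)
Conditions: NaH, THF, 0 °C to rt; then toluene, 150 °C (sealed tube)
Reagents that add atoms: none
Why: Alkoxide addition–elimination on the β-chloro enone gives the allyl vinylogous ester, whose thermal Claisen rearrangement runs through a transition state with the carbinol methyl pseudo-equatorial, so the (R)-C–O stereocentre is relayed suprafacially to the new (S)-configured C4 and an (E)-alkene while the ring carbon ends as a non-stereogenic dione carbon.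

Step 3
Reactants: 5 2-[(2S,3E)-pent-3-en-2-yl]cyclohexane-1,3-dione; 6 (2Z)-but-2-ene-1,4-diyl diacetate
Product: 8 (4S)-4-(2,6-dioxocyclohexyl)pentyl acetate, via allylic acetate 7 (not isolated)
Conditions: Hoveyda–Grubbs II (5 mol %), CH2Cl2, 40 °C; then 2-NO2C6H4SO2NHNH2, Et3N, rt
Reagents that add atoms: none
Why: Olefin cross-metathesis with the symmetrical allylic diacetate replaces the propenyl terminus by a CH2OAc-bearing one, and diimide generated in the same flask reduces the new disubstituted alkene without double-bond migration, allylic C–O hydrogenolysis or loss of the C4 configuration.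

Step 4
Reactants: 8 (4S)-4-(2,6-dioxocyclohexyl)pentyl acetate
Product: 9 (4S)-4-(7-oxo-1,4-dioxaspiro[4.5]decan-6-yl)pentyl acetate
Conditions: 2-ethyl-2-methyl-1,3-dioxolane, TsOH·H2O (cat.), rt
Reagents that add atoms: 2-ethyl-2-methyl-1,3-dioxolane, CCC1(C)OCCO1
Why: Acid-catalysed transketalisation of the symmetrical 2-alkyl-1,3-dione gives one constitutional mono-ketal, because the remaining carbonyl is then flanked by the ketal and the branched side chain and reacts much more slowly.

Step 5
Reactants: 9 (4S)-4-(7-oxo-1,4-dioxaspiro[4.5]decan-6-yl)pentyl acetate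
Product: 11 (4S)-4-(7-oxo-1,4-dioxaspiro[4.5]dec-8-en-6-yl)pentyl acetate, via silyl enol ether 10 (not isolated)
Conditions: LiHMDS, TMSCl, THF, −78 °C; then Pd(OAc)2, MeCN, rt
Reagents that add atoms: chlorotrimethylsilane, C[Si](C)(C)Cl (its atoms stay only in 10)
Why: Saegusa–Ito oxidation, in which LiHMDS with internal TMSCl quench enolises the ketone kinetically toward the unhindered C7 methylene (not the tertiary C5–H and not the less acidic acetate) and Pd(OAc)2 turns the silyl enol ether into the C7=C8 enone, which cannot aromatise because C10 is locked as the ketal.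

Step 6
Reactants: 11 (4S)-4-(7-oxo-1,4-dioxaspiro[4.5]dec-8-en-6-yl)pentyl acetate
Product: 12 (4S)-4-(8-iodo-7-oxo-1,4-dioxaspiro[4.5]dec-8-en-6-yl)pentyl acetate
Conditions: I2, pyridine, CH2Cl2, 0 °C to rt
Reagents that add atoms: iodine, II
Why: α-Iodination of the cyclic enone by a Baylis–Hillman-type sequence of pyridine conjugate addition, iodination of the enolate and elimination, which places iodine on C7.

Step 7
Reactants: 12 (4S)-4-(8-iodo-7-oxo-1,4-dioxaspiro[4.5]dec-8-en-6-yl)pentyl acetate; 13 ethynyl(triethyl)silane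
Product: 14 (4S)-4-{7-oxo-8-[(triethylsilyl)ethynyl]-1,4-dioxaspiro[4.5]dec-8-en-6-yl}pentyl acetate
Conditions: PdCl2(PPh3)2 (5 mol %), CuI (10 mol %), i-Pr2NH, THF, rt
Reagents that add atoms: none
Why: Sonogashira coupling of the electron-poor α-iodo enone installs the two carbons that become C11 and C13 of the lactone, the silyl group blocking the alkyne during the next step.

Step 8
Reactants: 14 (4S)-4-{7-oxo-8-[(triethylsilyl)ethynyl]-1,4-dioxaspiro[4.5]dec-8-en-6-yl}pentyl acetate
Product: 16 (4S)-4-{(8S,9R)-9-hydroxy-7-oxo-8-[(triethylsilyl)ethynyl]-1,4-dioxaspiro[4.5]decan-6-yl}pentyl acetate, via boronate 15 (not isolated)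
Conditions: CuCl (5 mol %), Josiphos-type bisphosphine (6 mol %), NaOt-Bu (10 mol %), B2pin2, MeOH, THF, rt; then 30 % H2O2, pH 7 buffer, 0 °C
Reagents that add atoms: bis(pinacolato)diboron, CC1(C)OB(OC1(C)C)B1OC(C)(C)C(C)(C)O1 (boron stays only in 15); hydrogen peroxide, OO
Why: Copper-catalysed enantioselective conjugate borylation of the cyclic enone, in which the chiral bisphosphine (enantiomer chosen for the 9R carbinol, sense to be confirmed on enone 11) controls the face of the β-carbon attacked by Cu–Bpin, followed by stereoretentive C–B oxidation, the doubly activated α-CH then equilibrating to the trans-diequatorial arrangement of alkynyl and hydroxyl groups.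

Step 9
Reactants: 16 (4S)-4-{(8S,9R)-9-hydroxy-7-oxo-8-[(triethylsilyl)ethynyl]-1,4-dioxaspiro[4.5]decan-6-yl}pentyl acetate
Product: 17 (4S)-4-[(8S,9R)-8-ethynyl-9-hydroxy-7-oxo-1,4-dioxaspiro[4.5]decan-6-yl]pentyl acetate
Conditions: TBAF, AcOH, THF, 0 °C
Reagents that add atoms: none
Why: Fluoride-induced protodesilylation of the alkynylsilane, buffered with acetic acid so that the β-hydroxy ketone suffers neither retro-aldol cleavage nor elimination and the acetate survives.

Step 10
Reactants: 17 (4S)-4-[(8S,9R)-8-ethynyl-9-hydroxy-7-oxo-1,4-dioxaspiro[4.5]decan-6-yl]pentyl acetate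
Product: 18 (4S)-4-[(3aS,7aR)-3-methylidene-2,4-dioxohexahydro-2H-spiro[1-benzofuran-6,2'-[1,3]dioxolan]-5-yl]pentyl acetate
Conditions: PdCl2 (5 mol %), SnCl2 (5 mol %), PPh3 (10 mol %), CO (7 bar), MeCN, 70 °C
Reagents that add atoms: carbon monoxide, [C-]#[O+]
Why: Palladium-catalysed cyclocarbonylation of a homopropargylic alcohol (Markovnikov alkoxycarbonylation of the terminal alkyne by the neighbouring hydroxyl) converts the trans-2-ethynylcyclohexanol unit directly into the trans-fused α-methylene-γ-butyrolactone under neutral conditions and creates no stereocentre.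

Step 11
Reactants: 18 (4S)-4-[(3aS,7aR)-3-methylidene-2,4-dioxohexahydro-2H-spiro[1-benzofuran-6,2'-[1,3]dioxolan]-5-yl]pentyl acetate
Product: 19 (4S)-4-[(3aS,7aR)-6-hydroxy-3-methylidene-2,4-dioxo-2,3,3a,4,7,7a-hexahydro-1-benzofuran-5-yl]pentyl acetate
Conditions: PPTS, acetone/H2O, 50 °C
Reagents that add atoms: water, O
Why: Mild acid-catalysed ketal hydrolysis releases the second carbonyl and the product enolises to the vinylogous acid, which removes the labile C5 stereocentre, while β-elimination of the lactone oxygen is disfavoured because the C8–O bond of the rigid trans-fused bicycle is equatorial and poorly aligned with the enol π system.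

Step 12
Reactants: 19 (4S)-4-[(3aS,7aR)-6-hydroxy-3-methylidene-2,4-dioxo-2,3,3a,4,7,7a-hexahydro-1-benzofuran-5-yl]pentyl acetate
Product: 20 (4S)-4-[(3aS,7aR)-3-methylidene-2,4-dioxo-6-(trifluoromethanesulfonyloxy)-2,3,3a,4,7,7a-hexahydro-1-benzofuran-5-yl]pentyl acetate
Conditions: Tf2O, 2,6-lutidine, CH2Cl2, −78 °C
Reagents that add atoms: trifluoromethanesulfonic anhydride, O=S(=O)(OS(=O)(=O)C(F)(F)F)C(F)(F)F
Why: O-Sulfonylation of the vinylogous acid at low temperature is expected at the less hindered oxygen on C10 (flanked by the C9 methylene), not at the oxygen on C6 next to the ring-fusion carbon C7, and the weak hindered base spares the acidic C7–H.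

Step 13
Reactants: 21 (tributylstannyl)methanol
Product: 22 (tributylstannyl)methyl 2-methylpropanoate
Conditions: i-PrCOCl, pyridine, DMAP (cat.), CH2Cl2, 0 °C
Reagents that add atoms: 2-methylpropanoyl chloride, CC(C)C(Cl)=O
Why: DMAP-catalysed acylation of the primary stannyl alcohol with the acid chloride.

Step 14
Reactants: 20 (4S)-4-[(3aS,7aR)-3-methylidene-2,4-dioxo-6-(trifluoromethanesulfonyloxy)-2,3,3a,4,7,7a-hexahydro-1-benzofuran-5-yl]pentyl acetate; 22 (tributylstannyl)methyl 2-methylpropanoate
Product: 23 [(3aS,7aR)-5-[(2S)-5-acetoxypentan-2-yl]-3-methylidene-2,4-dioxo-2,3,3a,4,7,7a-hexahydro-1-benzofuran-6-yl]methyl 2-methylpropanoate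
Conditions: Pd2(dba)3 (5 mol %), AsPh3 (20 mol %), CuI (20 mol %), LiCl, NMP, 45 °C
Reagents that add atoms: none
Why: Stille coupling in which Pd(0) inserts into the C10–O bond of the vinylogous acyl triflate, the oxygen-bearing CH2 group of 22 passes from tin via copper to palladium, and reductive elimination forges the sp2–sp3 C10–C14 bond. The closest known reactions are the couplings of vinyl and aryl triflates with (hydroxymethyl)- and (alkoxymethyl)tributylstannanes. No ring is closed and no stereocentre is formed, and the position of the tetrasubstituted C5=C10 alkene is dictated by the enol triflate. The step needs selective transfer of the CH2O group over butyl, which the α-oxygen substituent and the copper co-catalyst provide, and it needs the triflate to react faster than a Heck reaction at the exocyclic methylene or ionisation of the allylic ester in the product, which the highly activated β-triflyloxy enone, the weakly donating AsPh3 ligand and the low temperature secure. The base-free medium protects the acidic C7–H and with it the ring-fusion configuration.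

Step 15
Reactants: 23 [(3aS,7aR)-5-[(2S)-5-acetoxypentan-2-yl]-3-methylidene-2,4-dioxo-2,3,3a,4,7,7a-hexahydro-1-benzofuran-6-yl]methyl 2-methylpropanoate
Product: 24 [(3aR,4S,7aR)-5-[(2S)-5-acetoxypentan-2-yl]-4-hydroxy-3-methylidene-2-oxo-2,3,3a,4,7,7a-hexahydro-1-benzofuran-6-yl]methyl 2-methylpropanoate (CNP0246650.1)
Conditions: (R)-Me-CBS (1 equiv), catecholborane, toluene/CH2Cl2, −78 to −40 °C
Reagents that add atoms: none
Why: Corey–Bakshi–Shibata reduction under catalyst control, in which the tetrasubstituted alkenyl branch (C5) is the large and C7 the small substituent so that the (R)-oxazaborolidine delivers hydride to the face giving the (S)-carbinol cis to the C7–C11 bond, while catecholborane at low temperature reduces the enone 1,2 without touching the α-methylene lactone or the esters.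

Compound list
1 | (3E)-pent-3-en-2-one | C/C=C/C(C)=O | starting material
2 | (2R,3E)-pent-3-en-2-ol | C/C=C/[C@@H](C)O | intermediate
3 | 3-chlorocyclohex-2-en-1-one | O=C1C=C(Cl)CCC1 | starting material
4 | 3-{[(2R,3E)-pent-3-en-2-yl]oxy}cyclohex-2-en-1-one | C/C=C/[C@@H](C)OC1=CC(=O)CCC1 | intermediate
5 | 2-[(2S,3E)-pent-3-en-2-yl]cyclohexane-1,3-dione | O=C1CCCC(=O)C1[C@@H](C)/C=C/C | intermediate
6 | (2Z)-but-2-ene-1,4-diyl diacetate | CC(=O)OC/C=C\COC(C)=O | starting material
7 | (2E,4S)-4-(2,6-dioxocyclohexyl)pent-2-en-1-yl acetate | O=C1CCCC(=O)C1[C@@H](C)/C=C/COC(C)=O | intermediate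
8 | (4S)-4-(2,6-dioxocyclohexyl)pentyl acetate | O=C1CCCC(=O)C1[C@@H](C)CCCOC(C)=O | intermediate
9 | (4S)-4-(7-oxo-1,4-dioxaspiro[4.5]decan-6-yl)pentyl acetate (C6 epimers) | O=C1CCCC2(OCCO2)C1[C@@H](C)CCCOC(C)=O | intermediate
10 | (4S)-4-{7-[(trimethylsilyl)oxy]-1,4-dioxaspiro[4.5]dec-7-en-6-yl}pentyl acetate (C6 epimers) | C[Si](C)(C)OC1=CCCC2(OCCO2)C1[C@@H](C)CCCOC(C)=O | intermediate
11 | (4S)-4-(7-oxo-1,4-dioxaspiro[4.5]dec-8-en-6-yl)pentyl acetate (C6 epimers) | O=C1C=CCC2(OCCO2)C1[C@@H](C)CCCOC(C)=O | intermediate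
12 | (4S)-4-(8-iodo-7-oxo-1,4-dioxaspiro[4.5]dec-8-en-6-yl)pentyl acetate (C6 epimers) | O=C1C(I)=CCC2(OCCO2)C1[C@@H](C)CCCOC(C)=O | intermediate
13 | ethynyl(triethyl)silane | C#C[Si](CC)(CC)CC | starting material
14 | (4S)-4-{7-oxo-8-[(triethylsilyl)ethynyl]-1,4-dioxaspiro[4.5]dec-8-en-6-yl}pentyl acetate (C6 epimers) | O=C1C(C#C[Si](CC)(CC)CC)=CCC2(OCCO2)C1[C@@H](C)CCCOC(C)=O | intermediate
15 | pinacol boronate of 16: Bpin in place of the 9-hydroxyl, same configuration (C6 epimers) | CC1(C)OB(OC1(C)C)[C@@H]1CC2(OCCO2)C([C@@H](C)CCCOC(C)=O)C(=O)[C@H]1C#C[Si](CC)(CC)CC | intermediate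
16 | (4S)-4-{(8S,9R)-9-hydroxy-7-oxo-8-[(triethylsilyl)ethynyl]-1,4-dioxaspiro[4.5]decan-6-yl}pentyl acetate (C6 epimers; alkynyl and hydroxyl trans) | O[C@@H]1CC2(OCCO2)C([C@@H](C)CCCOC(C)=O)C(=O)[C@H]1C#C[Si](CC)(CC)CC | intermediate
17 | (4S)-4-[(8S,9R)-8-ethynyl-9-hydroxy-7-oxo-1,4-dioxaspiro[4.5]decan-6-yl]pentyl acetate (C6 epimers) | O[C@@H]1CC2(OCCO2)C([C@@H](C)CCCOC(C)=O)C(=O)[C@H]1C#C | intermediate
18 | (4S)-4-[(3aS,7aR)-3-methylidene-2,4-dioxohexahydro-2H-spiro[1-benzofuran-6,2'-[1,3]dioxolan]-5-yl]pentyl acetate (trans-fused lactone; C5 epimers) | C=C1C(=O)O[C@@H]2CC3(OCCO3)C([C@@H](C)CCCOC(C)=O)C(=O)[C@@H]12 | intermediate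
19 | (4S)-4-[(3aS,7aR)-6-hydroxy-3-methylidene-2,4-dioxo-2,3,3a,4,7,7a-hexahydro-1-benzofuran-5-yl]pentyl acetate (enol form of the 1,3-dione) | C=C1C(=O)O[C@@H]2CC(O)=C([C@@H](C)CCCOC(C)=O)C(=O)[C@@H]12 | intermediate
20 | (4S)-4-[(3aS,7aR)-3-methylidene-2,4-dioxo-6-(trifluoromethanesulfonyloxy)-2,3,3a,4,7,7a-hexahydro-1-benzofuran-5-yl]pentyl acetate | C=C1C(=O)O[C@@H]2CC(OS(=O)(=O)C(F)(F)F)=C([C@@H](C)CCCOC(C)=O)C(=O)[C@@H]12 | intermediate
21 | (tributylstannyl)methanol | CCCC[Sn](CCCC)(CCCC)CO | starting material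
22 | (tributylstannyl)methyl 2-methylpropanoate | CCCC[Sn](CCCC)(CCCC)COC(=O)C(C)C | intermediate
23 | [(3aS,7aR)-5-[(2S)-5-acetoxypentan-2-yl]-3-methylidene-2,4-dioxo-2,3,3a,4,7,7a-hexahydro-1-benzofuran-6-yl]methyl 2-methylpropanoate | C=C1C(=O)O[C@@H]2CC(COC(=O)C(C)C)=C([C@@H](C)CCCOC(C)=O)C(=O)[C@@H]12 | intermediate
24 | [(3aR,4S,7aR)-5-[(2S)-5-acetoxypentan-2-yl]-4-hydroxy-3-methylidene-2-oxo-2,3,3a,4,7,7a-hexahydro-1-benzofuran-6-yl]methyl 2-methylpropanoate | C=C1C(=O)O[C@@H]2CC(COC(=O)C(C)C)=C([C@@H](C)CCCOC(C)=O)[C@@H](O)[C@@H]12 | target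

Total step count: 15
Longest linear sequence: 14 steps (steps 1 to 12, then 14 and 15; step 13 is a one-step side branch)

Steps most likely to fail

Step 12. The sulfonylation may take place at the wrong enol oxygen (leaving group on C6 instead of C10), and base may trigger β-elimination of the lactone oxygen followed by aromatisation of the dione. The fallback sets out from 16 and fixes the position of the leaving group through the ketal carbon. Silylation (TBSOTf, 2,6-lutidine) would give the tert-butyldimethylsilyl ether F1. Thiophenol with BF3·OEt2 would exchange the dioxolane for a vinylogous thioester, the β-(phenylsulfanyl) enone F2, in which sulfur sits on C10 by construction. A Liebeskind–Srogl coupling of F2 with 22 (Pd2(dba)3, tri(2-furyl)phosphine, copper(I) thiophene-2-carboxylate, THF, 50 °C) would form the same C10–C14 bond and give the coupled silyl ether F3. TBAF/AcOH would remove both silyl groups to give the alkynol F4, and cyclocarbonylation as in step 10 would return to the route at 23.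

Step 8. The borylcupration of the α-alkynyl enone may proceed with poor facial selectivity, or the silylalkyne may be borylated in competition. The fallback sets out from 14: asymmetric nucleophilic epoxidation of the enone (cinchona-derived primary amine salt, aqueous H2O2) would give the epoxy ketone F5. Samarium diiodide (THF/MeOH, −78 °C) would then cleave the Cα–O bond reductively and leave the β-hydroxyl in place, returning to the route at 16 after equilibration of the α-centre.

Step 15. Hydride may be delivered to the wrong face of the C6 ketone (the intrinsic axial attack of the ring leads to the equatorial epimer), or the α-methylene lactone may be reduced in a conjugate sense. The fallback sets out from 23 and uses the substrate bias on purpose. Luche reduction (NaBH4, CeCl3, MeOH, −78 °C) would give the 6-epimeric alcohol F6, and Mitsunobu inversion with formic acid (PPh3, DIAD) would give the formate F7. Mild methanolysis of the formate (KHCO3, MeOH, 0 °C), which leaves acetate, isobutyrate and lactone intact, would return to the route at 24.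

Further compounds
F1 | step 12 | (4S)-4-{(8S,9R)-9-[(tert-butyldimethylsilyl)oxy]-7-oxo-8-[(triethylsilyl)ethynyl]-1,4-dioxaspiro[4.5]decan-6-yl}pentyl acetate | CC(C)(C)[Si](C)(C)O[C@@H]1CC2(OCCO2)C([C@@H](C)CCCOC(C)=O)C(=O)[C@H]1C#C[Si](CC)(CC)CC
F2 | step 12 | (4S)-4-{(4R,5S)-4-[(tert-butyldimethylsilyl)oxy]-6-oxo-2-(phenylsulfanyl)-5-[(triethylsilyl)ethynyl]cyclohex-1-en-1-yl}pentyl acetate | CC(C)(C)[Si](C)(C)O[C@@H]1CC(Sc2ccccc2)=C([C@@H](C)CCCOC(C)=O)C(=O)[C@H]1C#C[Si](CC)(CC)CC
F3 | step 12 | (4S)-4-{(4R,5S)-4-[(tert-butyldimethylsilyl)oxy]-2-[(2-methylpropanoyloxy)methyl]-6-oxo-5-[(triethylsilyl)ethynyl]cyclohex-1-en-1-yl}pentyl acetate | CC(C)(C)[Si](C)(C)O[C@@H]1CC(COC(=O)C(C)C)=C([C@@H](C)CCCOC(C)=O)C(=O)[C@H]1C#C[Si](CC)(CC)CC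
F4 | step 12 | (4S)-4-{(4R,5S)-5-ethynyl-4-hydroxy-2-[(2-methylpropanoyloxy)methyl]-6-oxocyclohex-1-en-1-yl}pentyl acetate | O[C@@H]1CC(COC(=O)C(C)C)=C([C@@H](C)CCCOC(C)=O)C(=O)[C@H]1C#C
F5 | step 8 | 8,9-epoxide of 14, epoxide oxygen on the face that carries the 9-hydroxyl in 16 (C6 epimers) | O=C1C([C@@H](C)CCCOC(C)=O)C2(OCCO2)C[C@H]3O[C@@]13C#C[Si](CC)(CC)CC
F6 | step 15 | [(3aR,4R,7aR)-5-[(2S)-5-acetoxypentan-2-yl]-4-hydroxy-3-methylidene-2-oxo-2,3,3a,4,7,7a-hexahydro-1-benzofuran-6-yl]methyl 2-methylpropanoate | C=C1C(=O)O[C@@H]2CC(COC(=O)C(C)C)=C([C@@H](C)CCCOC(C)=O)[C@H](O)[C@@H]12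
F7 | step 15 | [(3aS,4S,7aR)-5-[(2S)-5-acetoxypentan-2-yl]-4-(formyloxy)-3-methylidene-2-oxo-2,3,3a,4,7,7a-hexahydro-1-benzofuran-6-yl]methyl 2-methylpropanoate | C=C1C(=O)O[C@@H]2CC(COC(=O)C(C)C)=C([C@@H](C)CCCOC(C)=O)[C@@H](OC=O)[C@@H]12
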